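**Strategy.** Everything rests on the C8–C9 bond (germacrane numbering) of the ten-membered carbocycle (ring A). The acetoxy carbinol C9 sits δ to the lactone carbonyl C12 through C8–C7=C11 of the fused butenolide (ring B), a vinylogous-aldol pattern. The precursor is an open chain carrying a (Z)-enal (C9) and a 4-(bromomethyl)butenolide (C8), two electrophilic carbons. Zinc reverses the polarity of the allylic bromide; the resulting butenolide dienolate attacks the aldehyde through its exocyclic γ-carbon. This closes ring A, creates the C9 carbinol and returns the C7=C11 double bond to ring B in one operation. Acetylation and desilylation finish the target.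

Key step: step 12

Remark: positions are given in germacrane numbering (ring carbons C1–C10, lactone carbonyl C12, hydroxymethyl C13); the sense of induction in steps 1 and 6 follows the accepted models, and the antipodal reagent or ligand would be used if it proved opposite.

Step 1
Reactants: 1 (E)-4,4-dimethoxy-2-methylbut-2-enal
Product: 2 (2E,4S)-1,1-dimethoxy-3-methylhepta-2,6-dien-4-ol
Conditions: (−)-Ipc2B(allyl) (1.3 equiv), Et2O, −78 °C; then NaOH, 30% H2O2, 0 → 23 °C
Reagents that add atoms: (−)-B-allyldiisopinocampheylborane, C=CCB([C@@H]1C[C@@H]2C[C@H]([C@H]1C)C2(C)C)[C@@H]1C[C@@H]2C[C@H]([C@H]1C)C2(C)C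
Why: Brown allylboration through a closed chair transition state, in which the isopinocampheyl groups of the (+)-α-pinene-derived reagent should direct allyl to the Si face of the α-methyl enal and set C3 as S, the acetal being inert.

Step 2
Reactants: 2 (2E,4S)-1,1-dimethoxy-3-methylhepta-2,6-dien-4-ol
Product: 3 (2E,4S)-1,1-dimethoxy-3-methylhepta-2,6-dien-4-yl 2-methylprop-2-enoate
Conditions: methacryloyl chloride, Et3N, DMAP (cat.), CH2Cl2, 0 °C
Reagents that add atoms: methacryloyl chloride, CC(=C)C(Cl)=O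
Why: DMAP-catalysed acylation of the secondary allylic alcohol with an acid chloride installs the methacrylate for ring closure without touching the stereocentre.

Step 3
Reactants: 3 (2E,4S)-1,1-dimethoxy-3-methylhepta-2,6-dien-4-yl 2-methylprop-2-enoate
Product: 4 (6S)-6-[(2E)-4,4-dimethoxybut-2-en-2-yl]-3-methyl-5,6-dihydro-2H-pyran-2-one
Conditions: second-generation Grubbs catalyst (5 mol %), CH2Cl2 (5 mM), 40 °C
Reagents that add atoms: none
Why: Ring-closing metathesis of the allyl group with the methacrylate should give the six-membered unsaturated lactone, whose ring fixes the future C1=C10 double bond as Z, while the trisubstituted alkene stays out of the reaction.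

Step 4
Reactants: 4 (6S)-6-[(2E)-4,4-dimethoxybut-2-en-2-yl]-3-methyl-5,6-dihydro-2H-pyran-2-one
Product: 6 (2E,4S,6Z)-4,8-dihydroxy-3,7-dimethylocta-2,6-dienal, via diol acetal 5 (not isolated)
Conditions: i-Bu2AlH (3.5 equiv), CH2Cl2, −78 → −20 °C; then 1 M aq. HCl, THF, 0 °C
Reagents that add atoms: water, O
Why: 1,2-Reduction of the unsaturated lactone opens it to the (Z)-allylic diol, and the acidic work-up hydrolyses the allylic dimethyl acetal to the (E)-enal, whose geometry prevents lactol formation (ester reduction, then acetal hydrolysis).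

Step 5
Reactants: 6 (2E,4S,6Z)-4,8-dihydroxy-3,7-dimethylocta-2,6-dienal
Product: 7 (2E,4S,6Z)-3,7-dimethyl-4,8-bis(triethylsilyloxy)octa-2,6-dienal
Conditions: Et3SiCl (2.4 equiv), imidazole, DMF, 0 °C
Reagents that add atoms: chlorotriethylsilane, CC[Si](Cl)(CC)CC
Why: Standard silylation protects both hydroxyl groups as a primary and a secondary triethylsilyl ether that can be told apart later.

Step 6
Reactants: 7 (2E,4S,6Z)-3,7-dimethyl-4,8-bis(triethylsilyloxy)octa-2,6-dienal; 8 tert-butyl(diphenyl)(prop-2-yn-1-yloxy)silane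
Product: 9 (4S,5E,7S,9Z)-1-(tert-butyldiphenylsilyloxy)-6,10-dimethyl-7,11-bis(triethylsilyloxy)undeca-5,9-dien-2-yn-4-ol
Conditions: Me2Zn (3 equiv), (R,R)-ProPhenol (20 mol %), Ph3P=O (40 mol %), toluene, 0 °C
Reagents that add atoms: none
Why: Zinc–ProPhenol-catalysed enantioselective alkynylation of the enal, in which the dinuclear zinc catalyst should deliver the zinc acetylide to the Re face and set the propargylic carbinol (future C6) as S, the configuration that the invertive steps 7 and 8 turn into 6R.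

Step 7
Reactants: 9 (4S,5E,7S,9Z)-1-(tert-butyldiphenylsilyloxy)-6,10-dimethyl-7,11-bis(triethylsilyloxy)undeca-5,9-dien-2-yn-4-ol
Product: 11 (aR,5E,7S,9Z)-2-[(tert-butyldiphenylsilyloxy)methyl]-6,10-dimethyl-7,11-bis(triethylsilyloxy)undeca-2,3,5,9-tetraenoic acid, via propargylic mesylate 10 (not isolated)
Conditions: MsCl, Et3N, THF, −78 °C; then Pd(PPh3)4 (5 mol %), CO (1 atm), H2O, THF, −78 → 0 °C
Reagents that add atoms: carbon monoxide, [C-]#[O+]; water, O
Why: Palladium-catalysed SN2′ carbonylation of a propargylic mesylate: zerovalent palladium displaces the mesylate anti to give an allenylpalladium species, and CO insertion with hydrolysis gives the 2,3-allenoic acid, so the carbinol configuration is carried into the allene axis.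

Step 8
Reactants: 11 (aR,5E,7S,9Z)-2-[(tert-butyldiphenylsilyloxy)methyl]-6,10-dimethyl-7,11-bis(triethylsilyloxy)undeca-2,3,5,9-tetraenoic acid
Product: 12 (5R)-3-[(tert-butyldiphenylsilyloxy)methyl]-5-[(1E,3S,5Z)-2,6-dimethyl-3,7-bis(triethylsilyloxy)hepta-1,5-dien-1-yl]-4-iodofuran-2(5H)-one
Conditions: I2 (1.5 equiv), NaHCO3, MeCN, 0 °C
Reagents that add atoms: iodine, II
Why: Iodolactonisation of the 2,3-allenoic acid (5-endo attack of the carboxylate on the iodine-activated C6=C7 bond, anti to iodine) should transfer the axial chirality to C6 as R and leave a vinyl iodide at C7.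

Step 9
Reactants: 12 (5R)-3-[(tert-butyldiphenylsilyloxy)methyl]-5-[(1E,3S,5Z)-2,6-dimethyl-3,7-bis(triethylsilyloxy)hepta-1,5-dien-1-yl]-4-iodofuran-2(5H)-one
Product: 13 (5R)-3-[(tert-butyldiphenylsilyloxy)methyl]-5-[(1E,3S,5Z)-2,6-dimethyl-3,7-bis(triethylsilyloxy)hepta-1,5-dien-1-yl]-4-(hydroxymethyl)furan-2(5H)-one
Conditions: Bu3SnCH2OH (1.5 equiv), Pd(PPh3)4 (10 mol %), 1,4-dioxane, 90 °C
Reagents that add atoms: (tributylstannyl)methanol, OC[Sn](CCCC)(CCCC)CCCC
Why: Stille hydroxymethylation of the activated β-iodobutenolide introduces C8 as a free allylic alcohol under neutral conditions that leave the silyl ethers and the lactone untouched.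

Step 10
Reactants: 13 (5R)-3-[(tert-butyldiphenylsilyloxy)methyl]-5-[(1E,3S,5Z)-2,6-dimethyl-3,7-bis(triethylsilyloxy)hepta-1,5-dien-1-yl]-4-(hydroxymethyl)furan-2(5H)-one
Product: 15 (5R)-4-(bromomethyl)-3-[(tert-butyldiphenylsilyloxy)methyl]-5-[(1E,3S,5Z)-2,6-dimethyl-3,7-bis(triethylsilyloxy)hepta-1,5-dien-1-yl]furan-2(5H)-one, via allylic mesylate 14 (not isolated)
Conditions: MsCl, Et3N, CH2Cl2, −20 °C; then LiBr, THF, 0 °C
Reagents that add atoms: lithium bromide, [Li+].[Br-]
Why: Mesylation of the primary allylic alcohol and SN2 displacement by bromide (Finkelstein-type) gives the allylic bromide without acid, so the silyl ethers survive.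

Step 11
Reactants: 15 (5R)-4-(bromomethyl)-3-[(tert-butyldiphenylsilyloxy)methyl]-5-[(1E,3S,5Z)-2,6-dimethyl-3,7-bis(triethylsilyloxy)hepta-1,5-dien-1-yl]furan-2(5H)-one
Product: 16 (5R)-4-(bromomethyl)-3-[(tert-butyldiphenylsilyloxy)methyl]-5-[(1E,3S,5Z)-2,6-dimethyl-7-oxo-3-(triethylsilyloxy)hepta-1,5-dien-1-yl]furan-2(5H)-one
Conditions: (COCl)2, DMSO, CH2Cl2, −78 → −40 °C; then Et3N, −78 → 0 °C
Reagents that add atoms: none
Why: Swern oxidation converts a primary triethylsilyl ether directly into the aldehyde (chloride-assisted desilylation of the activated sulfonium intermediate) while the secondary triethylsilyl and the tert-butyldiphenylsilyl ethers stay, giving the (Z)-enal without a separate deprotection.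

Step 12
Reactants: 16 (5R)-4-(bromomethyl)-3-[(tert-butyldiphenylsilyloxy)methyl]-5-[(1E,3S,5Z)-2,6-dimethyl-7-oxo-3-(triethylsilyloxy)hepta-1,5-dien-1-yl]furan-2(5H)-one
Product: 19 (3S,6R,9S)-13-(tert-butyldiphenylsilyloxy)-3,9-dihydroxygermacra-1(10)Z,4E,7(11)-trien-12,6-olide, via allylzinc bromide 17 (not isolated), via macrocyclic triethylsilyl ether 18 (not isolated)
Conditions: Zn dust (10 equiv, activated with BrCH2CH2Br and Me3SiCl), THF, 60 °C, 16 added over 10 h (final 2 mM); then AcOH–THF–H2O 3:1:1, 23 °C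
Reagents that add atoms: none
Why: Zinc inserts into the allylic C8–Br bond to give the zinc dienolate of the butenolide, which adds through its exocyclic γ-carbon C8 to the tethered aldehyde C9 while the double bond returns into ring B as C7=C11; mild acid then removes the C3 triethylsilyl ether. The closest known reaction type is the γ-selective zinc vinylogous Reformatsky reaction of γ-bromo enoates and butenolides with aldehydes, together with Reformatsky and Barbier macrocyclisations. Ring A closes in a 10-exo-trig mode on the aldehyde carbonyl under high dilution. C9 is set by substrate control: the C6 stereocentre and the rigid E-C4=C5 and Z-C1=C10 alkenes restrict the ring-forming conformer, attack is expected on the aldehyde face that leaves the zinc alkoxide outside the nascent ring to give 9S, and this is the least certain element. The step needs γ (C8) over α (C11) regioselectivity and 1,2-addition: C11 is fully substituted, so α-attack would build a quaternary centre in a bridged ring whose zinc aldolate should revert by retro-aldol at 60 °C, whereas the conjugated γ-adduct is the thermodynamic sink, and the covalent zinc reagent adds 1,2 to the enal and should not enolise C6–H.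

Step 13
Reactants: 19 (3S,6R,9S)-13-(tert-butyldiphenylsilyloxy)-3,9-dihydroxygermacra-1(10)Z,4E,7(11)-trien-12,6-olide
Product: 20 (3S,6R,9S)-3,9-diacetoxy-13-(tert-butyldiphenylsilyloxy)germacra-1(10)Z,4E,7(11)-trien-12,6-olide
Conditions: Ac2O, pyridine, DMAP (cat.), CH2Cl2, 0 → 23 °C
Reagents that add atoms: acetic anhydride, CC(=O)OC(C)=O
Why: DMAP-catalysed acetylation esterifies both secondary allylic alcohols (C3 and C9) with retention of configuration.

Step 14
Reactants: 20 (3S,6R,9S)-3,9-diacetoxy-13-(tert-butyldiphenylsilyloxy)germacra-1(10)Z,4E,7(11)-trien-12,6-olide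
Product: 21 (3S,6R,9S)-3,9-diacetoxy-13-hydroxygermacra-1(10)Z,4E,7(11)-trien-12,6-olide
Conditions: HF·pyridine, pyridine, THF, 0 → 23 °C
Reagents that add atoms: none
Why: Buffered fluoride cleavage of the primary tert-butyldiphenylsilyl ether frees the C13 alcohol without acetate migration or epimerisation of the base-sensitive C6 centre.

**Compound list**

1 | (E)-4,4-dimethoxy-2-methylbut-2-enal | O=C/C(C)=C/C(OC)OC | starting material
2 | (2E,4S)-1,1-dimethoxy-3-methylhepta-2,6-dien-4-ol | COC(OC)/C=C(\C)[C@@H](O)CC=C | intermediate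
3 | (2E,4S)-1,1-dimethoxy-3-methylhepta-2,6-dien-4-yl 2-methylprop-2-enoate | COC(OC)/C=C(\C)[C@@H](OC(=O)C(C)=C)CC=C | intermediate
4 | (6S)-6-[(2E)-4,4-dimethoxybut-2-en-2-yl]-3-methyl-5,6-dihydro-2H-pyran-2-one | COC(OC)/C=C(\C)[C@@H]1CC=C(C)C(=O)O1 | intermediate
5 | (2Z,5S,6E)-8,8-dimethoxy-2,6-dimethylocta-2,6-diene-1,5-diol | COC(OC)/C=C(\C)[C@@H](O)C/C=C(/C)CO | intermediate
6 | (2E,4S,6Z)-4,8-dihydroxy-3,7-dimethylocta-2,6-dienal | O=C/C=C(\C)[C@@H](O)C/C=C(/C)CO | intermediate
7 | (2E,4S,6Z)-3,7-dimethyl-4,8-bis(triethylsilyloxy)octa-2,6-dienal | O=C/C=C(\C)[C@@H](O[Si](CC)(CC)CC)C/C=C(/C)CO[Si](CC)(CC)CC | intermediate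
8 | tert-butyl(diphenyl)(prop-2-yn-1-yloxy)silane | C#CCO[Si](c1ccccc1)(c1ccccc1)C(C)(C)C | starting material
9 | (4S,5E,7S,9Z)-1-(tert-butyldiphenylsilyloxy)-6,10-dimethyl-7,11-bis(triethylsilyloxy)undeca-5,9-dien-2-yn-4-ol | CC(C)(C)[Si](c1ccccc1)(c1ccccc1)OCC#C[C@@H](O)/C=C(\C)[C@@H](O[Si](CC)(CC)CC)C/C=C(/C)CO[Si](CC)(CC)CC | intermediate
10 | (4S)-methanesulfonate of 9 | CC(C)(C)[Si](c1ccccc1)(c1ccccc1)OCC#C[C@@H](OS(C)(=O)=O)/C=C(\C)[C@@H](O[Si](CC)(CC)CC)C/C=C(/C)CO[Si](CC)(CC)CC | intermediate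
11 | (aR,5E,7S,9Z)-2-[(tert-butyldiphenylsilyloxy)methyl]-6,10-dimethyl-7,11-bis(triethylsilyloxy)undeca-2,3,5,9-tetraenoic acid | OC(=O)C(CO[Si](c1ccccc1)(c1ccccc1)C(C)(C)C)=[C@]=C([H])/C=C(\C)[C@@H](O[Si](CC)(CC)CC)C/C=C(/C)CO[Si](CC)(CC)CC | intermediate
12 | (5R)-3-[(tert-butyldiphenylsilyloxy)methyl]-5-[(1E,3S,5Z)-2,6-dimethyl-3,7-bis(triethylsilyloxy)hepta-1,5-dien-1-yl]-4-iodofuran-2(5H)-one | O=C1O[C@H](/C=C(\C)[C@@H](O[Si](CC)(CC)CC)C/C=C(/C)CO[Si](CC)(CC)CC)C(I)=C1CO[Si](c2ccccc2)(c2ccccc2)C(C)(C)C | intermediate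
13 | (5R)-3-[(tert-butyldiphenylsilyloxy)methyl]-5-[(1E,3S,5Z)-2,6-dimethyl-3,7-bis(triethylsilyloxy)hepta-1,5-dien-1-yl]-4-(hydroxymethyl)furan-2(5H)-one | O=C1O[C@H](/C=C(\C)[C@@H](O[Si](CC)(CC)CC)C/C=C(/C)CO[Si](CC)(CC)CC)C(CO)=C1CO[Si](c2ccccc2)(c2ccccc2)C(C)(C)C | intermediate
14 | methanesulfonate of 13 at the C8 hydroxyl | O=C1O[C@H](/C=C(\C)[C@@H](O[Si](CC)(CC)CC)C/C=C(/C)CO[Si](CC)(CC)CC)C(COS(C)(=O)=O)=C1CO[Si](c2ccccc2)(c2ccccc2)C(C)(C)C | intermediate
15 | (5R)-4-(bromomethyl)-3-[(tert-butyldiphenylsilyloxy)methyl]-5-[(1E,3S,5Z)-2,6-dimethyl-3,7-bis(triethylsilyloxy)hepta-1,5-dien-1-yl]furan-2(5H)-one | O=C1O[C@H](/C=C(\C)[C@@H](O[Si](CC)(CC)CC)C/C=C(/C)CO[Si](CC)(CC)CC)C(CBr)=C1CO[Si](c2ccccc2)(c2ccccc2)C(C)(C)C | intermediate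
16 | (5R)-4-(bromomethyl)-3-[(tert-butyldiphenylsilyloxy)methyl]-5-[(1E,3S,5Z)-2,6-dimethyl-7-oxo-3-(triethylsilyloxy)hepta-1,5-dien-1-yl]furan-2(5H)-one | O=C1O[C@H](/C=C(\C)[C@@H](O[Si](CC)(CC)CC)C/C=C(/C)C=O)C(CBr)=C1CO[Si](c2ccccc2)(c2ccccc2)C(C)(C)C | intermediate
17 | allylzinc bromide formed from 16 at C8 | O=C1O[C@H](/C=C(\C)[C@@H](O[Si](CC)(CC)CC)C/C=C(/C)C=O)C(C[Zn]Br)=C1CO[Si](c2ccccc2)(c2ccccc2)C(C)(C)C | intermediate
18 | (3S,6R,9S)-13-(tert-butyldiphenylsilyloxy)-9-hydroxy-3-(triethylsilyloxy)germacra-1(10)Z,4E,7(11)-trien-12,6-olide | O[C@H]1CC2=C(CO[Si](c3ccccc3)(c3ccccc3)C(C)(C)C)C(=O)O[C@@H]2/C=C(\C)[C@@H](O[Si](CC)(CC)CC)C/C=C\1C | intermediate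
19 | (3S,6R,9S)-13-(tert-butyldiphenylsilyloxy)-3,9-dihydroxygermacra-1(10)Z,4E,7(11)-trien-12,6-olide | O[C@H]1CC2=C(CO[Si](c3ccccc3)(c3ccccc3)C(C)(C)C)C(=O)O[C@@H]2/C=C(\C)[C@@H](O)C/C=C\1C | intermediate
20 | (3S,6R,9S)-3,9-diacetoxy-13-(tert-butyldiphenylsilyloxy)germacra-1(10)Z,4E,7(11)-trien-12,6-olide | CC(=O)O[C@H]1CC2=C(CO[Si](c3ccccc3)(c3ccccc3)C(C)(C)C)C(=O)O[C@@H]2/C=C(\C)[C@@H](OC(C)=O)C/C=C\1C | intermediate
21 | (3S,6R,9S)-3,9-diacetoxy-13-hydroxygermacra-1(10)Z,4E,7(11)-trien-12,6-olide | CC(=O)O[C@H]1CC2=C(CO)C(=O)O[C@@H]2/C=C(\C)[C@@H](OC(C)=O)C/C=C\1C | target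

Total step count: 14. Longest linear sequence: 14 steps (from 1; alkyne 8 is bought).

**Steps most likely to fail**

Step 12 (key step). What may go wrong: bond formation through the α-carbon C11 of the zinc dienolate instead of C8 (bridged kinetic adduct), reductive 1,4-elimination of silyloxide from C13, protonation or dimerisation of the organozinc before ring closure, and poor facial selectivity at the aldehyde. Fallback, from 15: the bromide is displaced with PhSO2Na (DMF, 0 °C) to give the allylic phenyl sulfone F1. The Swern oxidation of step 11 then gives the sulfonyl aldehyde F2. LiHMDS (1.05 equiv, THF, −78 °C, 2 mM) removes the doubly activated C8–H (flanked by the sulfone and the vinylogous lactone, far more acidic than C6–H), and the α-sulfonyl carbanion can add to the aldehyde only through C8. This gives the macrocyclic β-hydroxy sulfone F3 (Julia-type sulfone carbanion–aldehyde ring closure). SmI2 (THF–MeOH, −78 °C) then cleaves the C8–S bond reductively, with brief Et3N treatment if the deconjugated isomer forms, and the route is rejoined at 18.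

Step 7. What may go wrong: solvolysis or elimination of the doubly activated (allylic and propargylic) mesylate before oxidative addition, and competing ionisation toward an allylpalladium species, with loss of enantiopurity. Fallback, from 9: ClCO2Me and pyridine give the isolable propargylic methyl carbonate F4. Palladium-catalysed methoxycarbonylation (Pd2(dba)3, PPh3, CO 10 atm, MeOH, 45 °C) follows the same anti SN2′ course under neutral conditions and gives the methyl allenoate F5. I2 in MeCN–H2O lactonises the ester directly with loss of iodomethane, and the route is rejoined at 12.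

Step 11. What may go wrong: incomplete discrimination between the primary and the secondary triethylsilyl ether, halide exchange at the allylic bromide, or Z-to-E isomerisation of the enal under the amine base. Fallback, from 15: PPTS in MeOH–CH2Cl2 at −10 °C frees only the primary allylic alcohol F6, and MnO2 in CH2Cl2 oxidises it to the (Z)-enal, rejoining the route at 16.

Further compounds
F1 | step 12 | (5R)-3-[(tert-butyldiphenylsilyloxy)methyl]-5-[(1E,3S,5Z)-2,6-dimethyl-3,7-bis(triethylsilyloxy)hepta-1,5-dien-1-yl]-4-[(phenylsulfonyl)methyl]furan-2(5H)-one | O=C1O[C@H](/C=C(\C)[C@@H](O[Si](CC)(CC)CC)C/C=C(/C)CO[Si](CC)(CC)CC)C(CS(=O)(=O)c2ccccc2)=C1CO[Si](c2ccccc2)(c2ccccc2)C(C)(C)C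
F2 | step 12 | (5R)-3-[(tert-butyldiphenylsilyloxy)methyl]-5-[(1E,3S,5Z)-2,6-dimethyl-7-oxo-3-(triethylsilyloxy)hepta-1,5-dien-1-yl]-4-[(phenylsulfonyl)methyl]furan-2(5H)-one | O=C1O[C@H](/C=C(\C)[C@@H](O[Si](CC)(CC)CC)C/C=C(/C)C=O)C(CS(=O)(=O)c2ccccc2)=C1CO[Si](c2ccccc2)(c2ccccc2)C(C)(C)C
F3 | step 12 | 8-(phenylsulfonyl) derivative of 18 (both C8 epimers) | O[C@H]1C(S(=O)(=O)c3ccccc3)C2=C(CO[Si](c3ccccc3)(c3ccccc3)C(C)(C)C)C(=O)O[C@@H]2/C=C(\C)[C@@H](O[Si](CC)(CC)CC)C/C=C\1C
F4 | step 7 | (4S)-methyl carbonate of 9 | CC(C)(C)[Si](c1ccccc1)(c1ccccc1)OCC#C[C@@H](OC(=O)OC)/C=C(\C)[C@@H](O[Si](CC)(CC)CC)C/C=C(/C)CO[Si](CC)(CC)CC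
F5 | step 7 | methyl ester of 11 | COC(=O)C(CO[Si](c1ccccc1)(c1ccccc1)C(C)(C)C)=[C@]=C([H])/C=C(\C)[C@@H](O[Si](CC)(CC)CC)C/C=C(/C)CO[Si](CC)(CC)CC
F6 | step 11 | (5R)-4-(bromomethyl)-3-[(tert-butyldiphenylsilyloxy)methyl]-5-[(1E,3S,5Z)-7-hydroxy-2,6-dimethyl-3-(triethylsilyloxy)hepta-1,5-dien-1-yl]furan-2(5H)-one | O=C1O[C@H](/C=C(\C)[C@@H](O[Si](CC)(CC)CC)C/C=C(/C)CO)C(CBr)=C1CO[Si](c2ccccc2)(c2ccccc2)C(C)(C)C
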